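**Plan**

1. Retrosynthesis: the C5 and C7 phenols are masked as MOM ethers; ring C is then cut at C3–C4 together with the C2–H bond, giving a ring A benzaldehyde whose O1 carries the C2=C3 1-arylvinyl group.
2. Enabling feature: the C4 ketone sits on C4a of ring A, and O1 on the neighbouring C8a holds C2, which bears one hydrogen and ring B. A formyl C–H at C4 and an enol ether C2=C3 on O1 are therefore the two halves of an intramolecular alkene hydroacylation.
3. The C2=C3 methylene is cut next (ester methylenation), then the O1–C2 ester bond, giving a ring A salicylate and a ring B benzoic acid. The future aldehyde carbon is carried as a methyl ester until the enol ether exists, so the enol ether never meets acid.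
4. Ring A comes from methyl 2,4,6-trihydroxybenzoate (C8–prenyl bond by C-alkylation); ring B from 5-bromo-2-methoxybenzyl bromide (benzyl–allyl coupling, then carboxylation).
5. Forward: rings A and B are bought and joined as an aryl ester, the ester is methylenated, CO2Me is taken to CHO, ring C (the only ring formed) closes, and the MOM groups are removed.
6. Stereochemistry: the single stereocentre C2 (S) is created in the ring closure under control of the chiral bisphosphine on rhodium.

Key step: step 9

Assumption: the bisphosphine enantiomer is taken to be the one that delivers the 2S ketone.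

**Route**

Step 1
Reactants: 1 5-bromo-2-methoxybenzyl bromide; 2 2-methylallylmagnesium chloride
Product: 3 4-bromo-1-methoxy-2-(3-methylbut-3-enyl)benzene
Conditions: THF, 0 °C → rt
Reagents that add atoms: none
Why: Allylic Grignard reagents displace benzylic bromides directly (benzyl–allyl cross-coupling), the aryl bromide does not exchange at this temperature, and the symmetric 2-methylallyl unit leaves no regiochemical question.

Step 2
Reactants: 3 4-bromo-1-methoxy-2-(3-methylbut-3-enyl)benzene
Product: 5 4-methoxy-3-(3-methylbut-3-enyl)benzoic acid, via aryllithium 4 (not isolated)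
Conditions: n-BuLi, THF, −78 °C; then CO2; aq. HCl
Reagents that add atoms: carbon dioxide, O=C=O
Why: Bromine–lithium exchange at −78 °C outruns deprotonation of the benzylic and allylic positions, and the aryllithium is trapped by CO2 (halogen–metal exchange, then carboxylation).

Step 3
Reactants: 6 methyl 2,4,6-trihydroxybenzoate; 7 prenyl bromide
Product: 8 methyl 2,4,6-trihydroxy-3-(3-methylbut-2-enyl)benzoate
Conditions: DBU (1 equiv), THF, 0 °C → rt
Reagents that add atoms: none
Why: C-alkylation of an acylphloroglucinol phenoxide by a soft allylic bromide; the two open ring carbons of 6 are equivalent by symmetry, and one equivalent of bromide limits double alkylation.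

Step 4
Reactants: 8 methyl 2,4,6-trihydroxy-3-(3-methylbut-2-enyl)benzoate
Product: 9 methyl 2-hydroxy-4,6-bis(methoxymethoxy)-3-(3-methylbut-2-enyl)benzoate
Conditions: MOMCl (2.2 equiv), i-Pr2NEt, CH2Cl2, 0 °C → rt
Reagents that add atoms: chloromethyl methyl ether (MOMCl), COCCl
Why: Phenol etherification with an α-chloro ether; the para OH is the most acidic and reacts first, and of the two ortho OH groups the one flanked by the prenyl group is more hindered and keeps the hydrogen bond to the ester carbonyl, so it should stay free.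

Step 5
Reactants: 5 4-methoxy-3-(3-methylbut-3-enyl)benzoic acid; 9 methyl 2-hydroxy-4,6-bis(methoxymethoxy)-3-(3-methylbut-2-enyl)benzoate
Product: 11 methyl 2-{[4-methoxy-3-(3-methylbut-3-enyl)benzoyl]oxy}-4,6-bis(methoxymethoxy)-3-(3-methylbut-2-enyl)benzoate, via acid chloride 10 (not isolated)
Conditions: 1-chloro-N,N,2-trimethylprop-1-en-1-amine, CH2Cl2, 0 °C → rt; then 9, Et3N, DMAP, 0 °C → rt
Reagents that add atoms: none
Why: Acid chloride formation under neutral conditions (Ghosez reagent, no HCl to add to the 1,1-disubstituted alkene) followed by DMAP-catalysed O-acylation, which is forceful enough for the hindered, hydrogen-bonded phenol.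

Step 6
Reactants: 11 methyl 2-{[4-methoxy-3-(3-methylbut-3-enyl)benzoyl]oxy}-4,6-bis(methoxymethoxy)-3-(3-methylbut-2-enyl)benzoate
Product: 12 methyl 2-({1-[4-methoxy-3-(3-methylbut-3-enyl)phenyl]ethenyl}oxy)-4,6-bis(methoxymethoxy)-3-(3-methylbut-2-enyl)benzoate
Conditions: Cp2Ti(μ-CH2)(μ-Cl)AlMe2 (1.2 equiv), pyridine, THF/toluene, −40 → 0 °C; aq. NaOH quench
Reagents that add atoms: Tebbe reagent Cp2Ti(μ-CH2)(μ-Cl)AlMe2, C[Al-]1(C)C[Ti](C2C=CC=C2)(C2C=CC=C2)[Cl+]1
Why: Tebbe methylenation of an aryl benzoate to an aryl 1-arylvinyl ether; the aryl ester is electronically activated and open on both carbonyl faces, whereas the methyl ester lies twisted between two ortho oxygen substituents and is shielded like a 2,6-disubstituted benzoate, so a slight excess of the titanium carbene at low temperature should take the aryl ester only.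

Step 7
Reactants: 12 methyl 2-({1-[4-methoxy-3-(3-methylbut-3-enyl)phenyl]ethenyl}oxy)-4,6-bis(methoxymethoxy)-3-(3-methylbut-2-enyl)benzoate
Product: 13 [2-({1-[4-methoxy-3-(3-methylbut-3-enyl)phenyl]ethenyl}oxy)-4,6-bis(methoxymethoxy)-3-(3-methylbut-2-enyl)phenyl]methanol
Conditions: LiAlH4, THF, 0 °C → rt; H2O/aq. NaOH work-up
Reagents that add atoms: none
Why: Hydride reduction of an ester to the primary alcohol; enol ether, MOM ethers and alkenes are inert to LiAlH4, and the basic work-up keeps the electron-rich benzylic alcohol from ionising next to the enol ether.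

Step 8
Reactants: 13 [2-({1-[4-methoxy-3-(3-methylbut-3-enyl)phenyl]ethenyl}oxy)-4,6-bis(methoxymethoxy)-3-(3-methylbut-2-enyl)phenyl]methanol
Product: 14 2-({1-[4-methoxy-3-(3-methylbut-3-enyl)phenyl]ethenyl}oxy)-4,6-bis(methoxymethoxy)-3-(3-methylbut-2-enyl)benzaldehyde
Conditions: activated MnO2 (excess), CH2Cl2, rt
Reagents that add atoms: none
Why: MnO2 oxidation of a benzylic alcohol stops at the aldehyde under neutral heterogeneous conditions and leaves the acid-labile enol ether and the alkenes untouched.

Step 9
Reactants: 14 2-({1-[4-methoxy-3-(3-methylbut-3-enyl)phenyl]ethenyl}oxy)-4,6-bis(methoxymethoxy)-3-(3-methylbut-2-enyl)benzaldehyde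
Product: 15 (2S)-2-[4-methoxy-3-(3-methylbut-3-enyl)phenyl]-5,7-bis(methoxymethoxy)-8-(3-methylbut-2-enyl)chroman-4-one
Conditions: [Rh(cod)Cl]2 (2.5 mol %), DTBM-SEGPHOS (5.5 mol %, the single enantiomer giving 2S), Na[B(3,5-(CF3)2C6H3)4] (5 mol %), THF, 60 °C
Reagents that add atoms: none
Why: Proposed new method: the cationic monovalent rhodium bisphosphine complex, held by the C2=C3 alkene, inserts into the formyl C–H bond of 14 to give an acyl hydride of trivalent rhodium, the hydride migrates to C2 so that rhodium sits on the terminal C3, and reductive elimination from the seven-membered acyl alkyl rhodacycle forms C3–C4 and frees the catalyst. The closest known reaction type is the rhodium-catalysed enantioselective intramolecular hydroacylation of 1,1-disubstituted alkenes, as in the closure of 2-(1-arylvinyl)benzaldehydes to 3-arylindanones and of 2-(2-arylallyl)benzaldehydes to 3-aryl-1-tetralones; new here are the oxygen atom in the tether and an enol ether as the alkene. Ring C closes in a formally 6-endo-trig mode, both alkene carbons becoming ring atoms. C2, the only new stereocentre, is set by catalyst control, the chiral bisphosphine deciding which enantioface of C2=C3 takes up the hydride. The step needs regioselectivity for acyl transfer to the CH2 terminus, secured by the 1,1-disubstitution (the other mode would need a tertiary alkyl rhodium and a quaternary benzofuranone carbon), and chemoselectivity over the prenyl and 3-methylbut-3-enyl alkenes, secured because neither can reach the metal within the molecule and the enol ether has no allylic hydrogen to isomerise. Both ortho oxygens of the aldehyde are capped (MOM ether, enol ether) so that no phenoxide chelate can hold the acyl rhodium on the side turned away from the alkene, and no Brønsted acid is present that would attack the enol ether.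

Step 10
Reactants: 15 (2S)-2-[4-methoxy-3-(3-methylbut-3-enyl)phenyl]-5,7-bis(methoxymethoxy)-8-(3-methylbut-2-enyl)chroman-4-one
Product: 16 (2S)-5,7-dihydroxy-2-[4-methoxy-3-(3-methylbut-3-enyl)phenyl]-8-(3-methylbut-2-enyl)chroman-4-one
Conditions: HCl (1 M), MeOH/THF, 40 °C
Reagents that add atoms: none
Why: Acid-catalysed acetal exchange removes both MOM ethers (the one beside the ketone fastest); dilute acid at this temperature should not open ring C or epimerise C2, and is the usual way to unmask prenylated flavanones without protonating their alkenes.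

**Compound list**

1 | 5-bromo-2-methoxybenzyl bromide | COc1ccc(Br)cc1CBr | starting material
2 | 2-methylallylmagnesium chloride | C=C(C)C[Mg]Cl | starting material
3 | 4-bromo-1-methoxy-2-(3-methylbut-3-enyl)benzene | C=C(C)CCc1cc(Br)ccc1OC | intermediate
4 | [4-methoxy-3-(3-methylbut-3-enyl)phenyl]lithium | [Li]c1ccc(OC)c(CCC(C)=C)c1 | intermediate (not isolated)
5 | 4-methoxy-3-(3-methylbut-3-enyl)benzoic acid | C=C(C)CCc1cc(C(=O)O)ccc1OC | intermediate
6 | methyl 2,4,6-trihydroxybenzoate | COC(=O)c1c(O)cc(O)cc1O | starting material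
7 | prenyl bromide (1-bromo-3-methylbut-2-ene) | CC(C)=CCBr | starting material
8 | methyl 2,4,6-trihydroxy-3-(3-methylbut-2-enyl)benzoate | COC(=O)c1c(O)c(CC=C(C)C)c(O)cc1O | intermediate
9 | methyl 2-hydroxy-4,6-bis(methoxymethoxy)-3-(3-methylbut-2-enyl)benzoate | COC(=O)c1c(O)c(CC=C(C)C)c(OCOC)cc1OCOC | intermediate
10 | 4-methoxy-3-(3-methylbut-3-enyl)benzoyl chloride | C=C(C)CCc1cc(C(=O)Cl)ccc1OC | intermediate (not isolated)
11 | methyl 2-{[4-methoxy-3-(3-methylbut-3-enyl)benzoyl]oxy}-4,6-bis(methoxymethoxy)-3-(3-methylbut-2-enyl)benzoate | C=C(C)CCc1cc(C(=O)Oc2c(CC=C(C)C)c(OCOC)cc(OCOC)c2C(=O)OC)ccc1OC | intermediate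
12 | methyl 2-({1-[4-methoxy-3-(3-methylbut-3-enyl)phenyl]ethenyl}oxy)-4,6-bis(methoxymethoxy)-3-(3-methylbut-2-enyl)benzoate | C=C(C)CCc1cc(C(=C)Oc2c(CC=C(C)C)c(OCOC)cc(OCOC)c2C(=O)OC)ccc1OC | intermediate
13 | [2-({1-[4-methoxy-3-(3-methylbut-3-enyl)phenyl]ethenyl}oxy)-4,6-bis(methoxymethoxy)-3-(3-methylbut-2-enyl)phenyl]methanol | C=C(C)CCc1cc(C(=C)Oc2c(CC=C(C)C)c(OCOC)cc(OCOC)c2CO)ccc1OC | intermediate
14 | 2-({1-[4-methoxy-3-(3-methylbut-3-enyl)phenyl]ethenyl}oxy)-4,6-bis(methoxymethoxy)-3-(3-methylbut-2-enyl)benzaldehyde | C=C(C)CCc1cc(C(=C)Oc2c(CC=C(C)C)c(OCOC)cc(OCOC)c2C=O)ccc1OC | intermediate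
15 | (2S)-2-[4-methoxy-3-(3-methylbut-3-enyl)phenyl]-5,7-bis(methoxymethoxy)-8-(3-methylbut-2-enyl)chroman-4-one | C=C(C)CCc1cc([C@@H]2CC(=O)c3c(OCOC)cc(OCOC)c(CC=C(C)C)c3O2)ccc1OC | intermediate
16 | (2S)-5,7-dihydroxy-2-[4-methoxy-3-(3-methylbut-3-enyl)phenyl]-8-(3-methylbut-2-enyl)chroman-4-one (CNP0286775.1) | C=C(C)CCc1cc([C@@H]2CC(=O)c3c(O)cc(O)c(CC=C(C)C)c3O2)ccc1OC | target

**Step count**

Total: 10 steps. Longest linear sequence: 8 steps (steps 3–10 from 6; the ring B branch, steps 1, 2 and 5–10, is equally long).

**Steps most likely to fail**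

Step 9 (the proposed new method). The acyl rhodium hydride may lose CO before the hindered enol ether inserts. The β-aryloxy alkyl rhodium may expel the ring A aryloxide instead of undergoing reductive elimination. Enantioface discrimination may be poor. The fallback uses known chemistry, the rhodium-catalysed asymmetric 1,4-addition of an arylboronic acid to a chromone; it sets out from bromide 3 and returns at 15. Bromide 3 is lithiated (n-BuLi, THF, −78 °C), quenched with B(Oi-Pr)3 and hydrolysed to [4-methoxy-3-(3-methylbut-3-enyl)phenyl]boronic acid F1. Purchased 2,4,6-trihydroxyacetophenone is C-prenylated with 7 as in step 3 to 2,4,6-trihydroxy-3-(3-methylbut-2-enyl)acetophenone F2. This is etherified as in step 4 to 2-hydroxy-4,6-bis(methoxymethoxy)-3-(3-methylbut-2-enyl)acetophenone F3. Heating with N,N-dimethylformamide dimethyl acetal gives (E)-3-(dimethylamino)-1-[2-hydroxy-4,6-bis(methoxymethoxy)-3-(3-methylbut-2-enyl)phenyl]prop-2-en-1-one F4. This closes with loss of dimethylamine (AcOH, gentle warming) to 5,7-bis(methoxymethoxy)-8-(3-methylbut-2-enyl)chromen-4-one F5. Addition of F1 to F5 with [Rh(OH)(cod)]2 and a chiral diene or electron-poor chiral bisphosphine in aqueous toluene should give 15, and step 10 follows unchanged.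

Step 6. Chemoselectivity may be lost, the titanium carbene attacking the methyl ester as well, or the crowded aryl ester may react too slowly. The fallback forms the O1–C2 bond by C–O cross-coupling instead of forming C2=C3 by olefination; it sets out from 3 and 9 and returns at 12, bypassing steps 2 and 5. Lithiation of 3 (n-BuLi, −78 °C) and acylation with N-methoxy-N-methylacetamide gives 1-[4-methoxy-3-(3-methylbut-3-enyl)phenyl]ethanone F6. KN(SiMe3)2 and PhNTf2 convert it into 1-[4-methoxy-3-(3-methylbut-3-enyl)phenyl]ethenyl trifluoromethanesulfonate F7. Palladium-catalysed etherification of F7 with phenol 9 (Pd2(dba)3, bulky biarylphosphine, K3PO4, toluene) gives 12.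

Step 4. Etherification may occur at the hindered ortho OH in competition with the open one, giving positional isomers, or run on to the tris-ether. The fallback installs the protecting groups before the prenyl group, so that symmetry removes the question; it sets out from 6 and returns at 9, bypassing step 3. Ester 6 with MOMCl (2 equiv) and i-Pr2NEt gives methyl 2-hydroxy-4,6-bis(methoxymethoxy)benzoate F8; the two ortho OH groups are equivalent and the remaining one stays chelated. O-Alkylation with 7 (K2CO3, acetone) gives methyl 2,4-bis(methoxymethoxy)-6-(3-methylbut-2-enyloxy)benzoate F9. A 1,3-shift of the prenyl group from oxygen to the only free ortho carbon on MgSiO3 (Florisil) in toluene gives 9.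

**Further compounds**

F1 | step 9 | [4-methoxy-3-(3-methylbut-3-enyl)phenyl]boronic acid | C=C(C)CCc1cc(B(O)O)ccc1OC
F2 | step 9 | 2,4,6-trihydroxy-3-(3-methylbut-2-enyl)acetophenone | CC(=O)c1c(O)c(CC=C(C)C)c(O)cc1O
F3 | step 9 | 2-hydroxy-4,6-bis(methoxymethoxy)-3-(3-methylbut-2-enyl)acetophenone | CC(=O)c1c(O)c(CC=C(C)C)c(OCOC)cc1OCOC
F4 | step 9 | (E)-3-(dimethylamino)-1-[2-hydroxy-4,6-bis(methoxymethoxy)-3-(3-methylbut-2-enyl)phenyl]prop-2-en-1-one | CN(C)/C=C/C(=O)c1c(O)c(CC=C(C)C)c(OCOC)cc1OCOC
F5 | step 9 | 5,7-bis(methoxymethoxy)-8-(3-methylbut-2-enyl)chromen-4-one | O=c1ccoc2c(CC=C(C)C)c(OCOC)cc(OCOC)c12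
F6 | step 6 | 1-[4-methoxy-3-(3-methylbut-3-enyl)phenyl]ethanone | C=C(C)CCc1cc(C(C)=O)ccc1OC
F7 | step 6 | 1-[4-methoxy-3-(3-methylbut-3-enyl)phenyl]ethenyl trifluoromethanesulfonate | C=C(C)CCc1cc(C(=C)OS(=O)(=O)C(F)(F)F)ccc1OC
F8 | step 4 | methyl 2-hydroxy-4,6-bis(methoxymethoxy)benzoate | COC(=O)c1c(O)cc(OCOC)cc1OCOC
F9 | step 4 | methyl 2,4-bis(methoxymethoxy)-6-(3-methylbut-2-enyloxy)benzoate | COC(=O)c1c(OCC=C(C)C)cc(OCOC)cc1OCOC
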